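The ten-membered carbocycle is never closed: it is carried through the synthesis as the ring-fusion bond C3–C9 of a cyclopentene fused to ring A. The key step is an intermolecular [5+2] cycloaddition of a 3-oxidopyrylium ylide (C4–C8 with the future ether oxygen and the C17–C19 arm) onto the C3=C9 enone of a trans-hydrindenone. It forms C3–C4 and C8–C9, closes the 4,8-oxygen-bridged pyran O–C4–C5–C6–C7–C8 and sets C4 and C8 in one operation; ozonolysis of C3=C9 later unveils the oxa-bridged cyclodecane. The precursors are an Achmatowicz-derived acetoxypyranone and a hydrindenone that already holds C1, C10, C11 and C14.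

Key step: step 15

Remark (assumption): 4-methylfuran-2-carbaldehyde (1) is taken as a catalogue compound.
Remark (convention): all intermediates keep the briarane numbering of the target (C15 = methyl on C1, C16 = carbon on C5, C17/C18/C19 = lactone CH/CH3/C=O, C20 = epoxide CH2). On the hydrindane, β is the face of the C15 methyl and α the opposite face. "As in the target" means the same spatial arrangement as at that atom in 37, which is (1S,2R,3S,4R,6S,7R,8R,9S,10S,11R,14S,17R).

**Fragment A: acetoxypyranone 7**

Step 1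
Reactants: 1 4-methylfuran-2-carbaldehyde; 2 (4R)-4-benzyl-3-propanoyl-1,3-oxazolidin-2-one
Product: 4 syn-aldol imide (2R,3R), via boron Z-enolate 3 (not isolated)
Conditions: Bu2BOTf, i-Pr2NEt, CH2Cl2, −78 to 0 °C; then pH 7 buffer, MeOH, H2O2
Reagents that add atoms: none
Why: Evans syn-aldol reaction, in which the Z-boron enolate reacts through a Zimmerman–Traxler chair whose face is fixed by the (R)-benzyl auxiliary, so that C17 is set as R (the carbinol centre, future C8, is erased in step 15).

Step 2
Reactants: 4 syn-aldol imide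
Product: 5 prop-2-enyl (2R,3R)-3-hydroxy-2-methyl-3-(4-methylfuran-2-yl)propanoate
Conditions: allyl alcohol, MeMgBr, THF/CH2Cl2, 0 °C
Reagents that add atoms: allyl alcohol, C=CCO
Why: Transesterification of the N-acyl oxazolidinone with a bromomagnesium alkoxide removes the auxiliary without touching C17 and gives an ester that can later be cleaved without base.

Step 3
Reactants: 5 allyl ester
Product: 6 prop-2-enyl (2R)-2-[(2R)-6-hydroxy-5-methyl-3-oxo-3,6-dihydro-2H-pyran-2-yl]propanoate (anomers)
Conditions: NBS, NaHCO3, NaOAc, THF/H2O 4:1, 0 °C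
Reagents that add atoms: water, O
Why: Achmatowicz rearrangement, in which oxidation of the furan, hydrolysis to the ene-dione and closure of the carbinol oxygen onto the aldehyde give the 6-hydroxypyranone; the furan reacts far faster than the allyl group.

Step 4
Reactants: 6 pyranone lactol
Product: 7 prop-2-enyl (2R)-2-[(2R)-6-acetoxy-5-methyl-3-oxo-3,6-dihydro-2H-pyran-2-yl]propanoate (anomers)
Conditions: Ac2O, pyridine, DMAP (cat.), CH2Cl2, −20 to 0 °C
Reagents that add atoms: acetic anhydride, CC(=O)OC(C)=O
Why: O-Acylation of the lactol installs the anomeric leaving group needed for ylide formation.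

**Fragment B: hydrindenone 21**

Step 5
Reactants: 8 1,4-dioxaspiro[4.5]dec-6-en-8-one
Product: 9 7-iodo-1,4-dioxaspiro[4.5]dec-6-en-8-one
Conditions: I2, pyridine/CH2Cl2 1:1, 0 °C to rt
Reagents that add atoms: iodine, II
Why: Johnson α-iodination of the enone (pyridine adds in Baylis–Hillman fashion, the enolate is iodinated, pyridine is eliminated).

Step 6
Reactants: 9 iodo enone
Product: 10 7-methyl-1,4-dioxaspiro[4.5]dec-6-en-8-one
Conditions: MeB(OH)2, PdCl2(dppf) (5 mol %), K3PO4, dioxane/H2O, 80 °C
Reagents that add atoms: methylboronic acid, CB(O)O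
Why: Suzuki–Miyaura coupling of the 2-iodo enone installs the future C15 methyl.

Step 7
Reactants: 10 methyl enone; 11 vinylmagnesium bromide; 12 acrolein
Product: 14 (6R,7S)-6-ethenyl-7-[(1S)-1-hydroxyprop-2-en-1-yl]-7-methyl-1,4-dioxaspiro[4.5]decan-8-one, via magnesium enolate 13 (not isolated)
Conditions: CuBr·SMe2 (5 mol %), Josiphos-type ligand (6 mol %, antipode chosen for the 6R adduct), t-BuOMe, −78 °C; then acrolein, −78 °C; aq NH4Cl
Reagents that add atoms: none
Why: Copper-catalysed asymmetric conjugate addition of the Grignard reagent sets C10 under ligand control, and the enolate then adds to acrolein anti to the new vinyl group (C1 quaternary, trans to C10) through a Zimmerman–Traxler chair that places the C2 hydroxyl syn to the C15 methyl.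

Step 8
Reactants: 14 vinyl ketol
Product: 15 trans-hydrindenol (C14 ketone, C11 ethylene ketal, C3=C9, 2β-OH, H-10 α, C15 β)
Conditions: second-generation Grubbs catalyst (3 mol %), CH2Cl2 (0.01 M), 40 °C
Reagents that add atoms: none
Why: Ring-closing metathesis of the two terminal vinyl groups forms the trans-fused cyclopentene C3=C9, which is the template ring, without touching a stereocentre.

Step 9
Reactants: 15 trans-hydrindenol
Product: 16 diol (as 15, with 14α-OH)
Conditions: Me4NBH(OAc)3, MeCN/AcOH 1:1, −30 °C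
Reagents that add atoms: none
Why: Evans–Saksena reduction, in which the borohydride bound to the C2 oxygen delivers hydride intramolecularly to the β face of C14 and so gives the anti-1,3-diol with the axial 14α-hydroxyl of the target.

Step 10
Reactants: 16 diol ketal
Product: 17 keto diol (as 16, C11 ketone)
Conditions: PPTS, acetone/H2O 10:1, 55 °C
Reagents that add atoms: water, O
Why: Acid-catalysed acetal hydrolysis under conditions mild enough to leave the allylic alcohol and the C10 centre next to the new ketone alone.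

Step 11
Reactants: 17 keto diol
Product: 18 diene diol (as 17, C11=C20 exocyclic methylene)
Conditions: Zn, CH2Br2, TiCl4 (Lombardo reagent), THF/CH2Cl2, 0 °C to rt
Reagents that add atoms: dibromomethane, BrCBr
Why: Lombardo methylenation is non-basic, so the epimerisable C10–H next to the C11 ketone is not touched, and free hydroxyls are tolerated.

Step 12
Reactants: 18 diene diol
Product: 19 hydrindenone (C2 ketone conjugated with C3=C9, 14α-OH, C11=C20)
Conditions: MnO2, CH2Cl2, rt
Reagents that add atoms: none
Why: Manganese dioxide oxidises only the allylic C2 alcohol and so gives the cyclopentenone that will serve as the 2π partner.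

Step 13
Reactants: 19 hydrindenone
Product: 20 14α-acetoxy hydrindenone
Conditions: Ac2O, Et3N, DMAP, CH2Cl2, rt
Reagents that add atoms: acetic anhydride, CC(=O)OC(C)=O
Why: DMAP-catalysed acylation of the hindered axial C14 alcohol.

Step 14
Reactants: 20 14α-acetoxy hydrindenone
Product: 21 epoxy hydrindenone (11,20-epoxide with oxygen α as in the target, 14α-OAc, C2 ketone, C3=C9)
Conditions: mCPBA, NaHCO3, CH2Cl2, 0 °C
Reagents that add atoms: mCPBA, OOC(=O)c1cccc(Cl)c1
Why: Prilezhaev epoxidation of the only electron-rich alkene, with attack on the α face of the exocyclic methylene because the β (axial) face is blocked by the syn-axial C15 methyl, which gives C11 as in the target.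

**Union and elaboration**

Step 15
Reactants: 7 acetoxypyranone; 21 epoxy hydrindenone
Product: 23 cycloadduct (8-oxabicyclo[3.2.1]oct-3-en-2-one with O bridging C4 and C8, C7 ketone and C5(CH3)=C6, exo-fused through C3–C9 to the α face of the hydrindanone; C4, C8, C17 and ring A as in the target; H-3 and H-9 β), via oxidopyrylium ylide 22 (not isolated)
Conditions: i-Pr2NEt (3 equiv), MeCN, 40 °C, 7 (2.5 equiv) added over 6 h
Reagents that add atoms: none
Why: The amine removes the C8 proton of 7 and acetate leaves from C4 to give the 2-alkyl-5-methyl-3-oxidopyrylium ylide 22, which adds across C3=C9 of 21 in a concerted, asynchronous [5+2] cycloaddition, the classical intermolecular oxidopyrylium–alkene cycloaddition known for acrylates and cyclic enones. The step closes, both in cycloaddition mode, the tetrahydrofuran ring O–C4–C3–C9–C8 and the oxygen-bridged cycloheptenone C3–C4–C5–C6–C7–C8–C9, and with them the C3–C4 and C8–C9 bonds and the C4–O–C8 pyran of the target. The nucleophilic ylide terminus next to the oxide (C8) bonds to the enone β-carbon C9 and C4 to the α-carbon C3, the usual orientation with acceptor-substituted alkenes. C4 and C8 are set together by suprafacial addition across the planar ylide, and their sense relative to C1 and C10 follows from approach to the α face of the cyclopentenone, anti to the axial C15 methyl, in the exo topology that keeps ring A away from the C5-methyl/C7-oxido arm; C3 and C9 become cis (both are erased in step 22) and C17 is carried from step 1. The step therefore needs regio-, π-facial and exo selectivity: the first is electronic, the other two rest on the shape of the trans-hydrindenone and are the main risk, and slow addition of excess 7 keeps ylide dimerisation from outrunning the cycloaddition.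

Step 16
Reactants: 23 cycloadduct
Product: 24 diol (2β-OH; 7-OH on the face of the C3–C9 bridge, epimeric to the C7–O of the target)
Conditions: NaBH4 (excess), CeCl3·7H2O, MeOH/CH2Cl2, −40 to 0 °C
Reagents that add atoms: none
Why: Luche reduction, in which hydride adds 1,2 to the C7 enone from the exo face (side of the oxygen bridge) and to the C2 ketone from the α face; the C2 carbinol is re-oxidised in step 20.

Step 17
Reactants: 24 diol allyl ester
Product: 25 hydroxy acid (C19 carboxylic acid)
Conditions: Pd(PPh3)4 (5 mol %), morpholine, THF, rt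
Reagents that add atoms: none
Why: Palladium(0)-catalysed allyl transfer (Tsuji–Trost deallylation) frees the acid under neutral conditions that spare the acetate, the epoxide and C17.

Step 18
Reactants: 25 hydroxy acid
Product: 26 lactone (cis-fused C19–O–C7 γ-lactone, C7 as in the target, C5(CH3)=C6, 2β-OH)
Conditions: PPh3, DIAD, THF (0.005 M), 0 °C to rt
Reagents that add atoms: none
Why: Intramolecular Mitsunobu lactonisation, in which the carboxylate displaces the activated allylic C7 oxygen from the exo face with inversion, the only geometry that gives the cis-fused lactone, so that C7 is set as in the target.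

Step 19
Reactants: 26 lactone
Product: 27 allylic chloride (6-chloro as in the target, C5=C16 methylene)
Conditions: Ca(OCl)2, CO2 (dry ice), CH2Cl2/H2O, 0 °C
Reagents that add atoms: hypochlorous acid (from calcium hypochlorite), OCl
Why: Ene-type allylic chlorination, in which Cl+ adds to C6 of the trisubstituted alkene from the exo face, away from the C3–C9 bridge, and a proton is lost from C16 because C4 is a bridgehead, which sets C6 and the 5(16)-methylene.

Step 20
Reactants: 27 allylic chloride
Product: 29 enone (C2 ketone, C3=C9), via C2 ketone 28 (not isolated)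
Conditions: IBX (4 equiv), 4-methoxypyridine N-oxide, DMSO, 25 to 45 °C
Reagents that add atoms: none
Why: IBX oxidises the C2 alcohol and then dehydrogenates the ketone; C3 is the only enolisable α-position (C1 is quaternary) and C9 carries the only β-hydrogen, so the double bond can form only at C3=C9.

Step 21
Reactants: 29 enone
Product: 30 allylic alcohol (2β-OH, C2 as in the target, C3=C9)
Conditions: NaBH4, CeCl3·7H2O, MeOH, −40 °C
Reagents that add atoms: none
Why: Luche 1,2-reduction of the cyclopentenone from the α face, anti to the C15 methyl as with 17-keto steroids, sets C2.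

Step 22
Reactants: 30 allylic alcohol
Product: 31 seco-diketone (ten-membered ring opened, ketones at C3 and C9, 2-OH)
Conditions: O3 (1.05 equiv), pyridine (3 equiv), CH2Cl2, −78 °C
Reagents that add atoms: ozone, [O-][O+]=O
Why: Ozonolysis in the presence of pyridine gives the carbonyls directly; the tetrasubstituted, strained C3=C9 alkene reacts far faster than the 1,1-disubstituted alkene deactivated by the allylic chlorine, and its cleavage unveils the oxa-bridged ten-membered ring.

Step 23
Reactants: 31 seco-diketone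
Product: 32 2,3-diol (3-OH as in the target, C9 ketone)
Conditions: Me4NBH(OAc)3, MeCN/AcOH 3:1, −35 °C
Reagents that add atoms: none
Why: Hydroxyl-directed triacetoxyborohydride reduction delivers hydride to C3 from the face of the C2 oxygen and gives the trans-2,3-diol, i.e. C3 of the target, while the C9 ketone, which has no directing group, stays.

Step 24
Reactants: 32 2,3-diol
Product: 33 3-acetate
Conditions: Ac2O (1.2 equiv), pyridine, CH2Cl2, 0 °C
Reagents that add atoms: acetic anhydride, CC(=O)OC(C)=O
Why: Acylation without DMAP discriminates the C3 hydroxyl from the neopentylic C2 hydroxyl next to the quaternary C1.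

Step 25
Reactants: 33 3-acetate
Product: 34 2-O-triethylsilyl ether
Conditions: TESOTf, 2,6-lutidine, CH2Cl2, −78 °C
Reagents that add atoms: triethylsilyl triflate, CC[Si](CC)(CC)OS(=O)(=O)C(F)(F)F
Why: Silylation with the triflate protects the hindered C2 hydroxyl so that the later acetylation at C9 cannot reach it.

Step 26
Reactants: 34 2-O-triethylsilyl ether
Product: 35 9-alcohol (9S as in the target)
Conditions: NaBH4, MeOH/THF, −20 °C
Reagents that add atoms: none
Why: Borohydride reduction of the C9 ketone from the α face, which is flanked by H-10 whereas the β face is flanked by C11 and C7 and lies over the pyran bridge, should set C9.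

Step 27
Reactants: 35 9-alcohol
Product: 36 9-acetate
Conditions: Ac2O, DMAP, pyridine, 40 °C
Reagents that add atoms: acetic anhydride, CC(=O)OC(C)=O
Why: DMAP-catalysed acetylation of the hindered C9 alcohol.

Step 28
Reactants: 36 9-acetate
Product: 37 CNP0270816.1
Conditions: TBAF, AcOH, THF, 0 °C
Reagents that add atoms: none
Why: Buffered fluoride cleaves the Si–O bond and leaves the three acetates, the lactone, the epoxide and the allylic chloride untouched.

**Compound list**

1 | 4-methylfuran-2-carbaldehyde | Cc1coc(C=O)c1 | starting material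
2 | (4R)-4-benzyl-3-propanoyl-1,3-oxazolidin-2-one | CCC(=O)N1C(=O)OC[C@H]1Cc1ccccc1 | starting material
3 | dibutylboron (Z)-enolate of 2 | C/C=C(\OB(CCCC)CCCC)N1C(=O)OC[C@H]1Cc1ccccc1 | intermediate (not isolated)
4 | (4R)-4-benzyl-3-[(2R,3R)-3-hydroxy-2-methyl-3-(4-methylfuran-2-yl)propanoyl]-1,3-oxazolidin-2-one | Cc1coc(c1)[C@H](O)[C@@H](C)C(=O)N1C(=O)OC[C@H]1Cc1ccccc1 | intermediate
5 | prop-2-enyl (2R,3R)-3-hydroxy-2-methyl-3-(4-methylfuran-2-yl)propanoate | Cc1coc(c1)[C@H](O)[C@@H](C)C(=O)OCC=C | intermediate
6 | prop-2-enyl (2R)-2-[(2R)-6-hydroxy-5-methyl-3-oxo-3,6-dihydro-2H-pyran-2-yl]propanoate, anomers | CC1=CC(=O)[C@H](OC1O)[C@@H](C)C(=O)OCC=C | intermediate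
7 | prop-2-enyl (2R)-2-[(2R)-6-acetoxy-5-methyl-3-oxo-3,6-dihydro-2H-pyran-2-yl]propanoate, anomers | CC1=CC(=O)[C@H](OC1OC(C)=O)[C@@H](C)C(=O)OCC=C | intermediate
8 | 1,4-dioxaspiro[4.5]dec-6-en-8-one | O=C1C=CC2(CC1)OCCO2 | starting material
9 | 7-iodo-1,4-dioxaspiro[4.5]dec-6-en-8-one | O=C1C(I)=CC2(CC1)OCCO2 | intermediate
10 | 7-methyl-1,4-dioxaspiro[4.5]dec-6-en-8-one | CC1=CC2(CCC1=O)OCCO2 | intermediate
11 | vinylmagnesium bromide | C=C[Mg]Br | starting material
12 | acrolein | C=CC=O | starting material
13 | bromomagnesium enolate of the 6-ethenyl adduct (C10 as in the target) | C=C[C@H]1C2(CCC(O[Mg]Br)=C1C)OCCO2 | intermediate (not isolated)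
14 | (6R,7S)-6-ethenyl-7-[(1S)-1-hydroxyprop-2-en-1-yl]-7-methyl-1,4-dioxaspiro[4.5]decan-8-one | C=C[C@H]1C2(CCC(=O)[C@]1(C)[C@@H](O)C=C)OCCO2 | intermediate
15 | trans-hydrindenol: C14 ketone, C11 ethylene ketal, C3=C9, 2β-OH, H-10 α, C15 β | C1[C@H]2C3(CCC(=O)[C@]2(C)[C@@H](O)C=1)OCCO3 | intermediate
16 | diol: as 15 with 14α-OH | C1[C@H]2C3(CC[C@H](O)[C@]2(C)[C@@H](O)C=1)OCCO3 | intermediate
17 | keto diol: as 16 with free C11 ketone | C1[C@H]2C(=O)CC[C@H](O)[C@]2(C)[C@@H](O)C=1 | intermediate
18 | diene diol: as 17 with C11=C20 methylene | C1[C@H]2C(=C)CC[C@H](O)[C@]2(C)[C@@H](O)C=1 | intermediate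
19 | hydrindenone: C2 ketone, C3=C9, 14α-OH, C11=C20 | C1[C@H]2C(=C)CC[C@H](O)[C@]2(C)C(=O)C=1 | intermediate
20 | 14α-acetoxy hydrindenone | C1[C@H]2C(=C)CC[C@H](OC(C)=O)[C@]2(C)C(=O)C=1 | intermediate
21 | epoxy hydrindenone: 11,20-epoxide (O α), 14α-OAc, C2 ketone, C3=C9 | C1[C@H]2[C@]3(CC[C@H](OC(C)=O)[C@]2(C)C(=O)C=1)CO3 | intermediate
22 | 3-oxidopyrylium ylide (C4–C8, C16 methyl on C5, C17 arm on C8) | Cc1cc([O-])c([C@@H](C)C(=O)OCC=C)[o+]c1 | intermediate (not isolated)
23 | cycloadduct: oxygen-bridged enone (C7 ketone, C5(CH3)=C6) exo-fused via C3–C9 to the hydrindanone (C2 ketone), allyl ester | CC1[C@H]2O[C@@]([C@@H](C)C(=O)OCC=C)(C(=O)C=1)[C@@H]4[C@H]1[C@]3(CC[C@H](OC(C)=O)[C@]1(C)C(=O)[C@H]24)CO3 | intermediate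
24 | diol: 2β-OH and 7-OH (7-epi), allyl ester | CC1[C@H]2O[C@@]([C@@H](C)C(=O)OCC=C)([C@H](O)C=1)[C@@H]4[C@H]1[C@]3(CC[C@H](OC(C)=O)[C@]1(C)[C@@H](O)[C@H]24)CO3 | intermediate
25 | hydroxy acid: as 24 with C19 carboxylic acid | CC1[C@H]2O[C@@]([C@@H](C)C(=O)O)([C@H](O)C=1)[C@@H]4[C@H]1[C@]3(CC[C@H](OC(C)=O)[C@]1(C)[C@@H](O)[C@H]24)CO3 | intermediate
26 | lactone: cis C19–O–C7 γ-lactone, C5(CH3)=C6, 2β-OH, C3–C9 bond | CC1[C@H]2O[C@]3([C@@H](C)C(=O)O[C@H]3C=1)[C@@H]4[C@H]1[C@]3(CC[C@H](OC(C)=O)[C@]1(C)[C@@H](O)[C@H]24)CO3 | intermediate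
27 | allylic chloride: 6-Cl, C5=C16, 2β-OH, C3–C9 bond | C=C1[C@H]2O[C@]3([C@@H](C)C(=O)O[C@H]3[C@H]1Cl)[C@@H]4[C@H]1[C@]3(CC[C@H](OC(C)=O)[C@]1(C)[C@@H](O)[C@H]24)CO3 | intermediate
28 | C2 ketone of 27 | C=C1[C@H]2O[C@]3([C@@H](C)C(=O)O[C@H]3[C@H]1Cl)[C@@H]4[C@H]1[C@]3(CC[C@H](OC(C)=O)[C@]1(C)C(=O)[C@H]24)CO3 | intermediate (not isolated)
29 | enone: C2 ketone, C3=C9 | C=C1[C@H]2O[C@]3([C@@H](C)C(=O)O[C@H]3[C@H]1Cl)C4[C@H]1[C@]3(CC[C@H](OC(C)=O)[C@]1(C)C(=O)C2=4)CO3 | intermediate
30 | allylic alcohol: 2β-OH, C3=C9 | C=C1[C@H]2O[C@]3([C@@H](C)C(=O)O[C@H]3[C@H]1Cl)C4[C@H]1[C@]3(CC[C@H](OC(C)=O)[C@]1(C)[C@@H](O)C2=4)CO3 | intermediate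
31 | seco-diketone: ten-membered ring, C3 and C9 ketones, 2-OH | C=C1[C@H]2O[C@]3([C@@H](C)C(=O)O[C@H]3[C@H]1Cl)C(=O)[C@H]1[C@]3(CC[C@H](OC(C)=O)[C@]1(C)[C@@H](O)C2=O)CO3 | intermediate
32 | 2,3-diol with C9 ketone | C=C1[C@H]2O[C@]3([C@@H](C)C(=O)O[C@H]3[C@H]1Cl)C(=O)[C@H]1[C@]3(CC[C@H](OC(C)=O)[C@]1(C)[C@@H](O)[C@@H]2O)CO3 | intermediate
33 | 3-acetate with 2-OH and C9 ketone | C=C1[C@H]2O[C@]3([C@@H](C)C(=O)O[C@H]3[C@H]1Cl)C(=O)[C@H]1[C@]3(CC[C@H](OC(C)=O)[C@]1(C)[C@@H](O)[C@@H]2OC(C)=O)CO3 | intermediate
34 | 2-O-triethylsilyl ether of 33 | C=C1[C@H]2O[C@]3([C@@H](C)C(=O)O[C@H]3[C@H]1Cl)C(=O)[C@H]1[C@]3(CC[C@H](OC(C)=O)[C@]1(C)[C@@H](O[Si](CC)(CC)CC)[C@@H]2OC(C)=O)CO3 | intermediate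
35 | 9-alcohol (9S), 2-O-TES | C=C1[C@H]2O[C@]3([C@@H](C)C(=O)O[C@H]3[C@H]1Cl)[C@@H](O)[C@H]1[C@]3(CC[C@H](OC(C)=O)[C@]1(C)[C@@H](O[Si](CC)(CC)CC)[C@@H]2OC(C)=O)CO3 | intermediate
36 | 9-acetate, 2-O-TES | C=C1[C@H]2O[C@]3([C@@H](C)C(=O)O[C@H]3[C@H]1Cl)[C@@H](OC(C)=O)[C@H]1[C@]3(CC[C@H](OC(C)=O)[C@]1(C)[C@@H](O[Si](CC)(CC)CC)[C@@H]2OC(C)=O)CO3 | intermediate
37 | CNP0270816.1 | C=C1[C@H]2O[C@]3([C@@H](C)C(=O)O[C@H]3[C@H]1Cl)[C@@H](OC(C)=O)[C@H]1[C@]3(CC[C@H](OC(C)=O)[C@]1(C)[C@@H](O)[C@@H]2OC(C)=O)CO3 | target

**Summary**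

Total step count: 28.
Longest linear sequence: 24 steps (steps 5–14, then 15–28).

**Steps most likely to fail**

Step 15. The cis-disubstituted enone 21 may react too slowly, so that dimerisation of ylide 22 consumes the pyranone and the exo preference is eroded. The fallback sets out from 21 and comes back at 23. Compound 21 is brominated and dehydrobrominated (Br2, CH2Cl2, −78 °C, then Et3N) to the 3-bromo enone F1; 2-halo cycloalkenones are established as much more reactive 2π partners. Cycloaddition with 7 under the conditions of step 15 gives the 3-bromo cycloadduct F2 with the same orientation (the halogen-bearing carbon again bonds to C4). Radical debromination (Bu3SnH, AIBN, benzene, 80 °C) then gives 23, because the C3 radical can take up hydrogen only in the one open position.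

Step 7. The copper catalyst may discriminate poorly between the faces of the hindered α-methyl, γ-quaternary enone 10, which would give low enantiomeric purity. The fallback sets out from 10 and comes back at 15. Conjugate addition and aldol are run without ligand (CuI cat.) to give 14 together with the enantiomeric ketol F3, and ring-closing metathesis as in step 8 gives 15 together with the enantiomeric hydrindenol F4. The racemate is resolved with a lipase (Amano PS, vinyl acetate, t-BuOMe): by the empirical rule for lipase acylation of secondary alcohols the R-configured carbinol of F4 is acylated to the enantiomeric acetate F5, and 15 (S carbinol) is recovered unchanged.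

Step 26. Hydride may approach C9 of the medium ring from the β face, which would give poor facial selectivity. The fallback sets out from 34 and comes back at 36. The reduction is run as in step 26, and the epimeric material, the 9-epi alcohol F6, is converted with inversion under Mitsunobu conditions with acetic acid (PPh3, DIAD, AcOH, toluene, 0 °C to rt). This installs the 9-acetate of 36 directly, so step 27 is not needed for that material.

**Further compounds**

F1 | step 15 | 3-bromo enone (21 with Br on C3) | C1[C@H]2[C@]3(CC[C@H](OC(C)=O)[C@]2(C)C(=O)C(Br)=1)CO3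
F2 | step 15 | 3-bromo cycloadduct (23 with Br in place of H-3) | CC1[C@H]2O[C@@]([C@@H](C)C(=O)OCC=C)(C(=O)C=1)[C@@H]4[C@H]1[C@]3(CC[C@H](OC(C)=O)[C@]1(C)C(=O)[C@]24Br)CO3
F3 | step 7 | enantiomeric ketol (ent-14) | C=C[C@@H]1C2(CCC(=O)[C@@]1(C)[C@H](O)C=C)OCCO2
F4 | step 7 | enantiomeric hydrindenol (ent-15) | C1[C@@H]2C3(CCC(=O)[C@@]2(C)[C@H](O)C=1)OCCO3
F5 | step 7 | enantiomeric acetate (acetate of ent-15) | C1[C@@H]2C3(CCC(=O)[C@@]2(C)[C@H](OC(C)=O)C=1)OCCO3
F6 | step 26 | 9-epi alcohol (9-epimer of 35) | C=C1[C@H]2O[C@]3([C@@H](C)C(=O)O[C@H]3[C@H]1Cl)[C@H](O)[C@H]1[C@]3(CC[C@H](OC(C)=O)[C@]1(C)[C@@H](O[Si](CC)(CC)CC)[C@@H]2OC(C)=O)CO3
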